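**Retrosynthetic overview**
- The target is a (3R)-3-hydroxyisoflavanone. Its only stereocentre, C3, is a tertiary carbinol bonded to C4(=O), to C2H2–O1 and to C1' of ring B.
- Enabling feature: C3–C4 is a latent 1,2-dicarbonyl. C1' is the ring B carbon ortho to the 2'-OH and para to the 4'-OMe, and the other free carbon, C6', lies beside the quaternary carbon on C5'. O2' stands 1,5 to C4.
- Key disconnection C3–C1': catalytic asymmetric ortho-Friedel–Crafts hydroxyalkylation of the unprotected ring B catechol by a seco-ring-C α-ketoester, followed in the same flask by lactonisation of O2' onto C4.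
- Ring order: rings A and B are bought as arenes. A temporary benzofuranone ring forms in the key step. Ring C closes last (C4–C4a, Parham cyclisation), and this opens the temporary ring again.
- The catechol comes from pyrogallol acetonide (prenyl ether, Claisen rearrangement, methylation, ketal hydrolysis). The ketoester comes from 4-iodoresorcinol (silylation, etherification with a bromomethylacrylate, ozonolysis).

Key step: step 8

TRIP is taken as whichever catalyst antipode leaves the Si face of the α-ketoester open. The sense of induction must be confirmed on the lactone.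

Step 1
Reactants: 1 2,2-dimethyl-1,3-benzodioxol-4-ol; 2 prenyl bromide (1-bromo-3-methylbut-2-ene)
Product: 3 2,2-dimethyl-4-[(3-methylbut-2-en-1-yl)oxy]-1,3-benzodioxole
Conditions: K2CO3, acetone, reflux
Reagents that add atoms: none
Why: Williamson ether synthesis, in which the only free phenol of 1 displaces the primary allylic bromide (SN2) and the ketal is inert to carbonate.

Step 2
Reactants: 3 2,2-dimethyl-4-[(3-methylbut-2-en-1-yl)oxy]-1,3-benzodioxole
Product: 4 2,2-dimethyl-5-(2-methylbut-3-en-2-yl)-1,3-benzodioxol-4-ol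
Conditions: PhNEt2, 190 °C, Ar
Reagents that add atoms: none
Why: Aromatic Claisen rearrangement, in which the [3,3] shift can end productively only at C5 (the single free ortho carbon), inverts the prenyl unit to the 1,1-dimethylallyl group, and is followed by fast tautomerisation in the basic solvent, which should hold back the Cope relay to the para carbon.

Step 3
Reactants: 4 2,2-dimethyl-5-(2-methylbut-3-en-2-yl)-1,3-benzodioxol-4-ol
Product: 5 4-methoxy-2,2-dimethyl-5-(2-methylbut-3-en-2-yl)-1,3-benzodioxole
Conditions: MeI, K2CO3, DMF, rt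
Reagents that add atoms: methyl iodide, CI
Why: Williamson O-methylation of the hindered phenol with a small electrophile in a dipolar aprotic solvent, with no other acidic site present.

Step 4
Reactants: 5 4-methoxy-2,2-dimethyl-5-(2-methylbut-3-en-2-yl)-1,3-benzodioxole
Product: 6 3-methoxy-4-(2-methylbut-3-en-2-yl)benzene-1,2-diol
Conditions: AcOH–H2O (4:1), reflux, Ar
Reagents that add atoms: none
Why: Acid hydrolysis of the aryl isopropylidene ketal, in which acetic acid is too weak to protonate the monosubstituted alkene and the oxygen next to the 1,1-dimethylallyl group is a methyl ether, so cyclisation onto the alkene is excluded.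

Step 5
Reactants: 7 4-iodobenzene-1,3-diol (4-iodoresorcinol)
Product: 8 2-iodo-5-[(triisopropylsilyl)oxy]phenol
Conditions: TIPSCl (1.0 equiv), imidazole, CH2Cl2, 0 °C
Reagents that add atoms: triisopropylsilyl chloride, CC(C)[Si](Cl)(C(C)C)C(C)C
Why: Regioselective silylation, in which the bulky silyl chloride should take the unhindered OH para to iodine and leave the OH flanked by iodine.

Step 6
Reactants: 8 2-iodo-5-[(triisopropylsilyl)oxy]phenol; 9 methyl 2-(bromomethyl)acrylate
Product: 10 methyl 2-({2-iodo-5-[(triisopropylsilyl)oxy]phenoxy}methyl)acrylate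
Conditions: K2CO3, acetone, rt
Reagents that add atoms: none
Why: Williamson etherification with an activated allylic bromide at room temperature, in which SN2 and SN2' attack lead to the same ether and the aryl TIPS ether survives.

Step 7
Reactants: 10 methyl 2-({2-iodo-5-[(triisopropylsilyl)oxy]phenoxy}methyl)acrylate
Product: 12 methyl 3-{2-iodo-5-[(triisopropylsilyl)oxy]phenoxy}-2-oxopropanoate, via secondary ozonide 11 (not isolated)
Conditions: O3, CH2Cl2, −78 °C (Sudan III end point); then Me2S, −78 °C → rt
Reagents that add atoms: ozone, [O-][O+]=O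
Why: Ozonolysis with reductive work-up cleaves the only C=C bond to the α-ketoester, and the dye end point keeps excess ozone away from the electron-rich ring and the aryl iodide.

Step 8
Reactants: 6 3-methoxy-4-(2-methylbut-3-en-2-yl)benzene-1,2-diol; 12 methyl 3-{2-iodo-5-[(triisopropylsilyl)oxy]phenoxy}-2-oxopropanoate
Product: 14 (3R)-3,7-dihydroxy-3-({2-iodo-5-[(triisopropylsilyl)oxy]phenoxy}methyl)-6-methoxy-5-(2-methylbut-3-en-2-yl)-1-benzofuran-2(3H)-one, via open hydroxy ester 13 (not isolated)
Conditions: TRIP (10 mol %, whichever enantiomer leads to the 3R lactone), 5 Å MS, toluene, 0 °C → rt, then 50 °C, Ar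
Reagents that add atoms: none
Why: The phosphoric acid binds both partners at once, its P–OH to the ketone oxygen of 12 and its P=O to the 1-OH of 6, so that C6 of 6 (ortho to that OH) attacks the ketone carbon in a closed transition state and re-aromatisation gives 13; this is the asymmetric ortho-selective Friedel–Crafts hydroxyalkylation of a phenol with an α-ketoester, an organocatalytic reaction type that is also known as a domino process with lactonisation. The new tertiary carbinol centre is controlled by the catalyst alone, whose 3,3'-aryl walls tell the flat CO2Me flank from the long CH2OAr flank and, in the appropriate enantiomer, should leave the Si face open, which gives (R). The phenolic OH next to the new bond then attacks the methyl ester (5-exo-trig) and closes the benzofuran-2(3H)-one ring with loss of methanol, which the sieves take up, so that the addition becomes irreversible. Regioselectivity is secured by the substrate, because the attacked carbon is ortho to OH and para to OMe, whereas the only other free ring carbon lies next to the quaternary 1,1-dimethylallyl carbon and cannot be reached from the hydrogen-bonded OH. Chemoselectivity follows from the 1,2-dicarbonyl, since the ketone, further activated by the α-aryloxy group, is far more electrophilic than the ester and O-addition to it is reversible. The lactone masks one of the two catechol OH groups and turns C4 into an activated aryl ester for the closure of ring C.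

Step 9
Reactants: 14 (3R)-3,7-dihydroxy-3-({2-iodo-5-[(triisopropylsilyl)oxy]phenoxy}methyl)-6-methoxy-5-(2-methylbut-3-en-2-yl)-1-benzofuran-2(3H)-one
Product: 15 (3R)-3-({2-iodo-5-[(triisopropylsilyl)oxy]phenoxy}methyl)-6-methoxy-5-(2-methylbut-3-en-2-yl)-3,7-bis[(triethylsilyl)oxy]-1-benzofuran-2(3H)-one
Conditions: TESOTf (2.5 equiv), 2,6-lutidine, CH2Cl2, 0 °C
Reagents that add atoms: triethylsilyl triflate, CC[Si](CC)(CC)OS(=O)(=O)C(F)(F)F
Why: Silyl triflate silylation covers the phenol and the hindered tertiary alcohol, which removes both acidic protons before the organolithium step and breaks no bond at C3.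

Step 10
Reactants: 15 (3R)-3-({2-iodo-5-[(triisopropylsilyl)oxy]phenoxy}methyl)-6-methoxy-5-(2-methylbut-3-en-2-yl)-3,7-bis[(triethylsilyl)oxy]-1-benzofuran-2(3H)-one
Product: 18 (3R)-3-[2,3-dihydroxy-4-methoxy-5-(2-methylbut-3-en-2-yl)phenyl]-3,7-dihydroxy-2,3-dihydro-4H-chromen-4-one, via aryllithium 16 (not isolated), via silylated chromanone 17 (not isolated)
Conditions: t-BuLi (2.0 equiv), THF–Et2O, −100 → −78 °C; AcOH; then TBAF–AcOH (1:1), THF, 0 °C, Ar
Reagents that add atoms: none
Why: Parham cyclisation, in which iodine–lithium exchange should outrun addition of t-BuLi to the carbonyl shielded by the fully substituted C3, the aryllithium attacks the lactone carbonyl (6-exo-trig) to close ring C and expel the ring B phenoxide, and buffered fluoride then removes all three silyl groups (any O-to-O silyl shift in 17 is irrelevant) while C3, which carries no hydrogen, keeps its configuration.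

**Compound list**
1 | 2,2-dimethyl-1,3-benzodioxol-4-ol | CC1(C)Oc2cccc(O)c2O1 | starting material
2 | prenyl bromide | CC(C)=CCBr | starting material
3 | 2,2-dimethyl-4-[(3-methylbut-2-en-1-yl)oxy]-1,3-benzodioxole | CC(C)=CCOc1cccc2OC(C)(C)Oc12 | intermediate
4 | 2,2-dimethyl-5-(2-methylbut-3-en-2-yl)-1,3-benzodioxol-4-ol | C=CC(C)(C)c1ccc2OC(C)(C)Oc2c1O | intermediate
5 | 4-methoxy-2,2-dimethyl-5-(2-methylbut-3-en-2-yl)-1,3-benzodioxole | C=CC(C)(C)c1ccc2OC(C)(C)Oc2c1OC | intermediate
6 | 3-methoxy-4-(2-methylbut-3-en-2-yl)benzene-1,2-diol | C=CC(C)(C)c1ccc(O)c(O)c1OC | intermediate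
7 | 4-iodobenzene-1,3-diol | Oc1ccc(I)c(O)c1 | starting material
8 | 2-iodo-5-[(triisopropylsilyl)oxy]phenol | Oc1cc(O[Si](C(C)C)(C(C)C)C(C)C)ccc1I | intermediate
9 | methyl 2-(bromomethyl)acrylate | C=C(CBr)C(=O)OC | starting material
10 | methyl 2-({2-iodo-5-[(triisopropylsilyl)oxy]phenoxy}methyl)acrylate | C=C(COc1cc(O[Si](C(C)C)(C(C)C)C(C)C)ccc1I)C(=O)OC | intermediate
11 | secondary ozonide (1,2,4-trioxolane, racemic) of 10 | COC(=O)C1(COc2cc(O[Si](C(C)C)(C(C)C)C(C)C)ccc2I)OCOO1 | intermediate
12 | methyl 3-{2-iodo-5-[(triisopropylsilyl)oxy]phenoxy}-2-oxopropanoate | COC(=O)C(=O)COc1cc(O[Si](C(C)C)(C(C)C)C(C)C)ccc1I | intermediate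
13 | methyl (2R)-2-[2,3-dihydroxy-4-methoxy-5-(2-methylbut-3-en-2-yl)phenyl]-2-hydroxy-3-{2-iodo-5-[(triisopropylsilyl)oxy]phenoxy}propanoate | COC(=O)[C@](O)(COc1cc(O[Si](C(C)C)(C(C)C)C(C)C)ccc1I)c1cc(C(C)(C)C=C)c(OC)c(O)c1O | intermediate
14 | (3R)-3,7-dihydroxy-3-({2-iodo-5-[(triisopropylsilyl)oxy]phenoxy}methyl)-6-methoxy-5-(2-methylbut-3-en-2-yl)-1-benzofuran-2(3H)-one | C=CC(C)(C)c1cc2c(OC(=O)[C@]2(O)COc2cc(O[Si](C(C)C)(C(C)C)C(C)C)ccc2I)c(O)c1OC | intermediate
15 | 3,7-bis(triethylsilyl) ether of 14, (3R) | C=CC(C)(C)c1cc2c(OC(=O)[C@]2(O[Si](CC)(CC)CC)COc2cc(O[Si](C(C)C)(C(C)C)C(C)C)ccc2I)c(O[Si](CC)(CC)CC)c1OC | intermediate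
16 | aryllithium from 15 (Li in place of I), (3R) | C=CC(C)(C)c1cc2c(OC(=O)[C@]2(O[Si](CC)(CC)CC)COc2cc(O[Si](C(C)C)(C(C)C)C(C)C)ccc2[Li])c(O[Si](CC)(CC)CC)c1OC | intermediate
17 | (3R)-3-{2-hydroxy-4-methoxy-5-(2-methylbut-3-en-2-yl)-3-[(triethylsilyl)oxy]phenyl}-3-[(triethylsilyl)oxy]-7-[(triisopropylsilyl)oxy]-2,3-dihydro-4H-chromen-4-one | C=CC(C)(C)c1cc([C@@]2(O[Si](CC)(CC)CC)COc3cc(O[Si](C(C)C)(C(C)C)C(C)C)ccc3C2=O)c(O)c(O[Si](CC)(CC)CC)c1OC | intermediate
18 | (3R)-3-[2,3-dihydroxy-4-methoxy-5-(2-methylbut-3-en-2-yl)phenyl]-3,7-dihydroxy-2,3-dihydro-4H-chromen-4-one | C=CC(C)(C)c1cc([C@@]2(O)COc3cc(O)ccc3C2=O)c(O)c(O)c1OC | target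

**Step count**
- Total step count: 10.
- Longest linear sequence: 7 (steps 1, 2, 3, 4, 8, 9, 10).

**Steps most likely to fail**

1. **Step 8.**
   - What may go wrong: the non-fluorinated ketoester may add too slowly under Brønsted acid catalysis. It may enolise and condense with itself. The catalyst may also discriminate the two faces poorly.
   - Fallback: stoichiometric auxiliary control inside a metal template. It sets out from 12 and 6 and returns at 14.
   - Transesterification of 12 with (−)-8-phenylmenthol (cat. Bu2SnO, toluene, reflux, removal of methanol) should give the 8-phenylmenthyl ketoester F1.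
   - Deprotonation of 6 with EtMgBr (2 equiv, CH2Cl2–toluene, 0 °C) should give the bis(bromomagnesium) catecholate F2.
   - F2 adds through its ortho carbon to the magnesium-chelated 1,2-dicarbonyl of F1. The phenyl ring of the auxiliary covers the Re face of that dicarbonyl, so Si attack should give the auxiliary-bearing hydroxy ester F3.
   - Warming with cat. p-TsOH in toluene lactonises F3 to 14 and returns the auxiliary.

2. **Step 10.**
   - What may go wrong: the alkyllithium may attack the lactone carbonyl in competition with the halogen–metal exchange. An organolithium may also add a second time to the liberated ketone.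
   - Fallback: the temporary ring is opened first, and a chelating acyl acceptor is combined with a milder organomagnesium. It sets out from 15 and returns at 18.
   - MeNH(OMe)·HCl and i-PrMgCl (THF, −20 °C) should open the lactone to the phenolic Weinreb amide F4.
   - TESCl and imidazole should give the fully silylated Weinreb amide F5.
   - Iodine–magnesium exchange with i-PrMgCl·LiCl (THF, −20 °C → rt) should give the arylmagnesium chloride F6. Its attack on the amide stops at the chelated tetrahedral stage and should release the tetrasilyl chromanone F7 on work-up.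
   - TBAF–AcOH then gives 18.

3. **Step 2.**
   - What may go wrong: the dienone may relay the allyl group to the para carbon by a Cope shift. The prenyl ether may fragment thermally. The product may isomerise further on long heating.
   - Fallback: the C–C bond is made by cross-coupling instead of a sigmatropic shift. It sets out from 1 and returns at 5.
   - Amine-mediated ortho-selective bromination (NBS, cat. i-Pr2NH, CH2Cl2, 0 °C) should give 5-bromo-2,2-dimethyl-1,3-benzodioxol-4-ol F8.
   - MeI and K2CO3 should give 5-bromo-4-methoxy-2,2-dimethyl-1,3-benzodioxole F9.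
   - A ligand-controlled γ-selective Suzuki–Miyaura coupling with prenylboronic acid pinacol ester (Pd(0), bulky biarylphosphine, K3PO4, THF–H2O) should deliver the 1,1-dimethylallyl arene 5.

Further compounds
F1 | step 8 | (1R,2S,5R)-5-methyl-2-(2-phenylpropan-2-yl)cyclohexyl 3-{2-iodo-5-[(triisopropylsilyl)oxy]phenoxy}-2-oxopropanoate | CC(C)(c1ccccc1)[C@@H]1CC[C@@H](C)C[C@H]1OC(=O)C(=O)COc1cc(O[Si](C(C)C)(C(C)C)C(C)C)ccc1I
F2 | step 8 | bis(bromomagnesium) catecholate of 6 | C=CC(C)(C)c1ccc(O[Mg]Br)c(O[Mg]Br)c1OC
F3 | step 8 | (1R,2S,5R)-5-methyl-2-(2-phenylpropan-2-yl)cyclohexyl (2R)-2-[2,3-dihydroxy-4-methoxy-5-(2-methylbut-3-en-2-yl)phenyl]-2-hydroxy-3-{2-iodo-5-[(triisopropylsilyl)oxy]phenoxy}propanoate | CC(C)(c1ccccc1)[C@@H]1CC[C@@H](C)C[C@H]1OC(=O)[C@](O)(COc1cc(O[Si](C(C)C)(C(C)C)C(C)C)ccc1I)c1cc(C(C)(C)C=C)c(OC)c(O)c1O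
F4 | step 10 | (2R)-2-{2-hydroxy-4-methoxy-5-(2-methylbut-3-en-2-yl)-3-[(triethylsilyl)oxy]phenyl}-3-{2-iodo-5-[(triisopropylsilyl)oxy]phenoxy}-N-methoxy-N-methyl-2-[(triethylsilyl)oxy]propanamide | CON(C)C(=O)[C@](O[Si](CC)(CC)CC)(COc1cc(O[Si](C(C)C)(C(C)C)C(C)C)ccc1I)c1cc(C(C)(C)C=C)c(OC)c(O[Si](CC)(CC)CC)c1O
F5 | step 10 | 2-O-triethylsilyl ether of F4, (2R) | CON(C)C(=O)[C@](O[Si](CC)(CC)CC)(COc1cc(O[Si](C(C)C)(C(C)C)C(C)C)ccc1I)c1cc(C(C)(C)C=C)c(OC)c(O[Si](CC)(CC)CC)c1O[Si](CC)(CC)CC
F6 | step 10 | arylmagnesium chloride from F5 (MgCl in place of I), (2R) | CON(C)C(=O)[C@](O[Si](CC)(CC)CC)(COc1cc(O[Si](C(C)C)(C(C)C)C(C)C)ccc1[Mg]Cl)c1cc(C(C)(C)C=C)c(OC)c(O[Si](CC)(CC)CC)c1O[Si](CC)(CC)CC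
F7 | step 10 | (3R)-3-{4-methoxy-5-(2-methylbut-3-en-2-yl)-2,3-bis[(triethylsilyl)oxy]phenyl}-3-[(triethylsilyl)oxy]-7-[(triisopropylsilyl)oxy]-2,3-dihydro-4H-chromen-4-one | C=CC(C)(C)c1cc([C@@]2(O[Si](CC)(CC)CC)COc3cc(O[Si](C(C)C)(C(C)C)C(C)C)ccc3C2=O)c(O[Si](CC)(CC)CC)c(O[Si](CC)(CC)CC)c1OC
F8 | step 2 | 5-bromo-2,2-dimethyl-1,3-benzodioxol-4-ol | CC1(C)Oc2ccc(Br)c(O)c2O1
F9 | step 2 | 5-bromo-4-methoxy-2,2-dimethyl-1,3-benzodioxole | CC1(C)Oc2ccc(Br)c(OC)c2O1
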